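(The numbers of this flask are made up; the result is computed.)

Two questions are put to each flask: which of substrate and target leads at the end, and how much of it stands there, in percent of the substrate charged.

    gas phase ⇌ dissolved gas, rate k1*(csat - [dissolved gas]) (k1 = 6.3 × 10⁻⁴ s⁻¹, csat = 21 mM)
    substrate + dissolved gas + catalyst ⇌ catalyst + target (K2 = 250 L mol⁻¹, k2 = 8.2 L² mol⁻² s⁻¹)
    substrate → decomposition product (k3 = 7.1 × 10⁻⁸ s⁻¹)
    dissolved gas ⇌ dormant form (K4 = 25, k4 = 5.4 × 10⁻⁵ s⁻¹)

| setting | alder | maple | larch |
|---|---|---|---|
| substrate | 0.20 M | 0.20 M | 0.20 M |
| gas phase | 21 mM (held) | 21 mM (held) | 21 mM (held) |
| catalyst | 0.16 mM | 0.21 mM | 0.27 mM |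
| time | 5.0 h | 5.0 h | 5.0 h |

- which of these there is most of at the end, counted by the substrate in it, alder (substrate / target)
- which of these there is most of at the end, counted by the substrate in it, maple (substrate / target)
- which of these there is most of at the end, counted by the substrate in it, larch (substrate / target)
- how much there is at the end of the one of these that leads, in percent of the substrate charged: alder
- how much there is at the end of the one of these that leads, in percent of the substrate charged: maple
- how much there is at the end of the one of these that leads, in percent of the substrate charged: larch

- at the start none of the gas is dissolved
- run time (alder): 5.0 h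

The substrate charge of 0.20 M is more than the saturation concentration of 21 mM, so we write the balance of the dissolved gas. It comes in by transfer and goes out by the catalysed step, which is pseudo-first-order in c(dissolved gas), with a constant equal to the rate constant times c(substrate) times c(catalyst). For alder as charged this gives two times, a supply time of 0.441 h and an uptake time of 1.06 h. We carry their ratio, 0.417, as the draw, the supply time divided by the uptake time at the substrate then present.

We set two other paths aside, because the passage to the dormant form, at 5.4 × 10⁻⁵ s⁻¹, is slower than transfer at 6.3 × 10⁻⁴ s⁻¹, and the half-life of substrate by decomposition, 110 d, is long against the 5.0 h of the run. The supply time is shorter than the run, so we let supply balance uptake, which gives c(dissolved gas) as the saturation value divided by one plus the draw, 14.8 mM in alder. We also drop the way back of the catalysed step. Substrate then decays with the rate constant times c(catalyst) times c(dissolved gas), leaving 70.5 % in alder, 65.6 % in maple and 61.2 % in larch. The leader is substrate in alder, substrate in maple and substrate in larch.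

The forecast, stepping by hand and “including the reverse reaction”, names substrate, substrate and substrate for alder, maple and larch, at 73.1 %, 68.6 % and 63.6 %. Its figure for alder stands higher than ours.

The simulation gives substrate in the lead in alder at 73.2 %, substrate in maple at 68.4 % and substrate in larch at 63.6 %. Alder's dissolved gas reads 15.4 mM at 5.00 h, where the draw, taken with the substrate then left, gives 16.1 mM. Alder left until 20 h has target in the lead, 68.9 % against 30.8 % of substrate, and its dissolved gas reads 18.4 mM, where the draw with that substrate gives 18.6 mM.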